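**Retrosynthetic overview**

1. Ring A is the 3-bromo-2-hydroxy-6-methoxy-4-methylphenyl ring; ring B is numbered B1 (bears the diaryl ketone), B2 (CHO), B3 (OH), B4 (H), B5 (OH), B6 (prenyl). The route rests on the alternating oxygenation of ring B along formyl carbon, B2, B3 (O), B4, B5 (O), B6, B1 (C=O outside the ring), the imprint of a folded poly-β-carbonyl chain whose last carbonyl, B1, is the inner carbon of an aryl 1,2-diketone.
2. Ring B is opened at B1–B2 (aldol cycloaromatisation) to the dioxinone-capped triketone 15; the dioxinone supplies the formyl carbon, B2, B3 and B4 and is reduced to the salicylaldehyde at the end.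
3. 15 is cut at B6–B1 (dianion acylation by the ring A α-keto Weinreb amide 6, so that both crowded carbonyl carbons arrive with ring A) and at the B6–prenyl bond (dianion alkylation of keto-dioxinone 10, placed before the acylation so that the prenyl position does not depend on a late alkylation of a polycarbonyl chain).
4. 6 comes from 3-methoxy-5-methylphenol by ortho-bromination, MOM protection and directed ortho-metalation with trapping by the oxalic bis-Weinreb amide 4.
5. Ring order: ring A and the dioxinone ring are bought; ring B is closed in step 7; the dioxinone (acetonide) ring is opened reductively in step 9.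

Key step: step 7

Remark (assumption): the target has no stereocentre. Compound 15 is racemic at B6 and compound 16 is a mixture of diastereomers; both are drawn in one keto form although they will exist largely as enol tautomers.

**Route**

Step 1
Reactants: 1 3-methoxy-5-methylphenol
Product: 2 2-bromo-5-methoxy-3-methylphenol
Conditions: NBS (1.0 equiv), i-Pr2NH (cat.), CH2Cl2, -78 to 0 °C
Reagents that add atoms: N-bromosuccinimide, O=C1CCC(=O)N1Br
Why: Amine-catalysed ortho-bromination of a phenol (electrophilic aromatic substitution): the N-bromoamine formed from NBS and i-Pr2NH is held by the phenol OH and should deliver bromine ortho to it, at the site para to OMe and not at the crowded site between the two oxygens; any para-bromo isomer is removed by chromatography.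

Step 2
Reactants: 2 2-bromo-5-methoxy-3-methylphenol
Product: 3 2-bromo-5-methoxy-1-(methoxymethoxy)-3-methylbenzene
Conditions: MOMCl, i-Pr2NEt, CH2Cl2, 0 °C to rt
Reagents that add atoms: chloromethyl methyl ether, COCCl
Why: Williamson-type O-alkylation of the phenol by the reactive α-chloro ether (MOM protection), which also turns this oxygen into a metalation director for step 3.

Step 3
Reactants: 3 2-bromo-5-methoxy-1-(methoxymethoxy)-3-methylbenzene; 4 N,N'-dimethoxy-N,N'-dimethyloxamide
Product: 6 2-[3-bromo-6-methoxy-2-(methoxymethoxy)-4-methylphenyl]-N-methoxy-N-methyl-2-oxoacetamide, via aryllithium 5 (not isolated)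
Conditions: lithium 2,2,6,6-tetramethylpiperidide (LiTMP, 1.2 equiv), THF, -78 °C; then 4 (1.5 equiv), -78 to 0 °C; AcOH
Reagents that add atoms: N,N'-dimethoxy-N,N'-dimethyloxamide (4), CON(C)C(=O)C(=O)N(C)OC
Why: Directed ortho-metalation: the hindered amide base removes the proton flanked by OMOM and OMe without bromine–lithium exchange (no proton stands ortho to bromine, so no aryne can form), and aryllithium 5 adds only once to the bis-Weinreb amide because the chelated tetrahedral adduct holds until the quench (Weinreb ketone synthesis).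

Step 4
Reactants: 7 2,2,6-trimethyl-4H-1,3-dioxin-4-one; 8 acetyl chloride
Product: 10 2,2-dimethyl-6-(2-oxopropyl)-4H-1,3-dioxin-4-one, via lithium dienolate 9 (not isolated)
Conditions: LiN(SiMe3)2, THF, -78 °C; then 8 (0.5 equiv), -78 °C; AcOH
Reagents that add atoms: acetyl chloride (8), CC(Cl)=O
Why: γ-C-Acylation of the lithium dienolate of the dioxinone (vinylogous Claisen condensation); half an equivalent of 8 is used because the more acidic product consumes a second equivalent of dienolate.

Step 5
Reactants: 10 2,2-dimethyl-6-(2-oxopropyl)-4H-1,3-dioxin-4-one; 11 prenyl bromide (1-bromo-3-methylbut-2-ene)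
Product: 13 2,2-dimethyl-6-(6-methyl-2-oxohept-5-en-1-yl)-4H-1,3-dioxin-4-one, via dilithium dianion 12 (not isolated)
Conditions: LiN(i-Pr)2 (2.1 equiv), THF, -78 to -20 °C; then 11 (1.0 equiv), -78 to 0 °C; AcOH
Reagents that add atoms: prenyl bromide (11), CC(C)=CCBr
Why: Weiler-type dianion alkylation: the second, more basic enolate (the methyl ketone terminus) of dianion 12 should react by SN2 displacement at the primary carbon of the allylic bromide, which fixes the prenyl group on the carbon that becomes B6.

Step 6
Reactants: 13 2,2-dimethyl-6-(6-methyl-2-oxohept-5-en-1-yl)-4H-1,3-dioxin-4-one; 6 2-[3-bromo-6-methoxy-2-(methoxymethoxy)-4-methylphenyl]-N-methoxy-N-methyl-2-oxoacetamide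
Product: 15 6-{3-[2-(3-bromo-6-methoxy-2-(methoxymethoxy)-4-methylphenyl)-2-oxoacetyl]-6-methyl-2-oxohept-5-en-1-yl}-2,2-dimethyl-4H-1,3-dioxin-4-one (racemic), via dilithium dianion 14 (not isolated)
Conditions: LiN(i-Pr)2 (2.1 equiv), THF, -78 °C; then 6 (0.9 equiv), -78 to -40 °C; AcOH, -78 °C
Reagents that add atoms: none
Why: Dianion C-acylation of a β-dicarbonyl by a Weinreb amide: the more basic terminal carbanion of 14 should attack the amide carbonyl of 6, because the neighbouring aryl ketone is blocked on both faces by the OMe and OMOM groups of ring A, and the chelated tetrahedral adduct holds until the cold acidic quench.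

Step 7
Reactants: 15 the diketo-dioxinone of step 6
Product: 17 5-[3-bromo-6-methoxy-2-(methoxymethoxy)-4-methylbenzoyl]-7-hydroxy-2,2-dimethyl-6-(3-methylbut-2-en-1-yl)-4H-1,3-benzodioxin-4-one, via aldol adduct 16 (not isolated)
Conditions: Et3N, CH2Cl2, 0 °C to rt; then AcOH, rt
Reagents that add atoms: none
Why: Et3N removes a B4 proton of 15 to give the extended dioxinone dienolate, whose carbon B2 (C5 of the dioxinone) adds to the B1 ketone in an intramolecular aldol reaction to give 16; loss of water across B1–B2 and enolisation of the B5 ketone towards B6 then give arene 17, the acetic acid treatment completing the dehydration. The closest known reaction is the amine-induced cycloaromatisation of 6-(2,4-dioxoalkyl)dioxinones to acetonide-protected resorcylates; the difference here is that the accepting carbonyl is the inner carbon of an aryl 1,2-diketone, a terminus that has not been tested but should be more electrophilic, not less. Ring B closes in a 6-(enolendo)-exo-trig mode. No stereocentre remains, since the B6 centre of 15 and both centres of 16 become sp2 on aromatisation. The step needs attack at B1 and not at the aroyl carbonyl, which ring size (six against seven) and the shielding of the aroyl carbonyl by the two ortho substituents of ring A should secure. Closure through the B5 enol oxygen onto the aroyl carbonyl to a hydroxyfuranone is hindered in the same way and is reversible, whereas aromatisation is not.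

Step 8
Reactants: 17 the benzodioxinone of step 7
Product: 18 5-[3-bromo-6-methoxy-2-(methoxymethoxy)-4-methylbenzoyl]-7-(methoxymethoxy)-2,2-dimethyl-6-(3-methylbut-2-en-1-yl)-4H-1,3-benzodioxin-4-one
Conditions: MOMCl, i-Pr2NEt, CH2Cl2, 0 °C to rt
Reagents that add atoms: chloromethyl methyl ether, COCCl
Why: MOM protection (O-alkylation) of the acidic B5 phenol, para to the lactone carbonyl, so that no aluminium phenoxide deactivates that carbonyl in step 9; the group matches the one on ring A and leaves with it.

Step 9
Reactants: 18 the bis-MOM benzodioxinone of step 8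
Product: 20 2-[3-bromo-6-methoxy-2-(methoxymethoxy)-4-methylbenzoyl]-6-hydroxy-4-(methoxymethoxy)-3-(3-methylbut-2-en-1-yl)benzaldehyde, via aluminium hemiacetal 19 (not isolated)
Conditions: i-Bu2AlH (1.2 equiv), CH2Cl2, -78 °C; then MeOH, aq. potassium sodium tartrate (KNaC4H4O6), rt
Reagents that add atoms: none
Why: Partial reduction of the aryl acylal lactone by i-Bu2AlH: one hydride adds to the benzodioxinone carbonyl to give hemiacetal 19, stable at -78 °C, which loses acetone on work-up to unveil the salicylaldehyde, while the tetra-ortho-substituted benzophenone carbonyl should be too shielded to react at this temperature.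

Step 10
Reactants: 20 the salicylaldehyde of step 9
Product: 21 pestalone B, 2-(3-bromo-2-hydroxy-6-methoxy-4-methylbenzoyl)-4,6-dihydroxy-3-(3-methylbut-2-en-1-yl)benzaldehyde
Conditions: HCl (aq. 3 M)/MeOH, rt
Reagents that add atoms: none
Why: Acid-catalysed acetal exchange with methanol should remove both MOM ethers (the one on ring A is helped by the ortho carbonyl) under conditions mild enough to leave the prenyl group uncyclised; any dimethyl acetal of the aldehyde reverts on aqueous work-up.

**Compound list**

1 | 3-methoxy-5-methylphenol | COc1cc(C)cc(O)c1 | starting material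
2 | 2-bromo-5-methoxy-3-methylphenol | COc1cc(C)c(Br)c(O)c1 | intermediate
3 | 2-bromo-5-methoxy-1-(methoxymethoxy)-3-methylbenzene | COCOc1cc(OC)cc(C)c1Br | intermediate
4 | N,N'-dimethoxy-N,N'-dimethyloxamide | CON(C)C(=O)C(=O)N(C)OC | starting material
5 | [3-bromo-6-methoxy-2-(methoxymethoxy)-4-methylphenyl]lithium | [Li]c1c(OC)cc(C)c(Br)c1OCOC | intermediate
6 | 2-[3-bromo-6-methoxy-2-(methoxymethoxy)-4-methylphenyl]-N-methoxy-N-methyl-2-oxoacetamide | CON(C)C(=O)C(=O)c1c(OC)cc(C)c(Br)c1OCOC | intermediate
7 | 2,2,6-trimethyl-4H-1,3-dioxin-4-one | CC1=CC(=O)OC(C)(C)O1 | starting material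
8 | acetyl chloride | CC(Cl)=O | starting material
9 | lithium 2,2-dimethyl-6-methylidene-6H-1,3-dioxin-4-olate (lithium dienolate of 7) | C=C1C=C(O[Li])OC(C)(C)O1 | intermediate
10 | 2,2-dimethyl-6-(2-oxopropyl)-4H-1,3-dioxin-4-one | CC(=O)CC1=CC(=O)OC(C)(C)O1 | intermediate
11 | prenyl bromide (1-bromo-3-methylbut-2-ene) | CC(C)=CCBr | starting material
12 | dilithium dianion of 10 (dienolate plus terminal ketone enolate) | C=C(O[Li])C=C1C=C(O[Li])OC(C)(C)O1 | intermediate
13 | 2,2-dimethyl-6-(6-methyl-2-oxohept-5-en-1-yl)-4H-1,3-dioxin-4-one | CC(C)=CCCC(=O)CC1=CC(=O)OC(C)(C)O1 | intermediate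
14 | dilithium dianion of 13 (enolate geometry not defined) | CC(C)=CCC=C(O[Li])C=C1C=C(O[Li])OC(C)(C)O1 | intermediate
15 | 6-{3-[2-(3-bromo-6-methoxy-2-(methoxymethoxy)-4-methylphenyl)-2-oxoacetyl]-6-methyl-2-oxohept-5-en-1-yl}-2,2-dimethyl-4H-1,3-dioxin-4-one (racemic, keto form drawn) | CC1(C)OC(=O)C=C(CC(=O)C(CC=C(C)C)C(=O)C(=O)c2c(OC)cc(C)c(Br)c2OCOC)O1 | intermediate
16 | 5-[3-bromo-6-methoxy-2-(methoxymethoxy)-4-methylbenzoyl]-5-hydroxy-2,2-dimethyl-6-(3-methylbut-2-en-1-yl)-5,8-dihydro-4H-1,3-benzodioxine-4,7(6H)-dione (aldol adduct, mixture of diastereomers) | CC1(C)OC(=O)C2=C(O1)CC(=O)C(CC=C(C)C)C2(O)C(=O)c1c(OC)cc(C)c(Br)c1OCOC | intermediate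
17 | 5-[3-bromo-6-methoxy-2-(methoxymethoxy)-4-methylbenzoyl]-7-hydroxy-2,2-dimethyl-6-(3-methylbut-2-en-1-yl)-4H-1,3-benzodioxin-4-one | CC1(C)OC(=O)c2c(O1)cc(O)c(CC=C(C)C)c2C(=O)c1c(OC)cc(C)c(Br)c1OCOC | intermediate
18 | 5-[3-bromo-6-methoxy-2-(methoxymethoxy)-4-methylbenzoyl]-7-(methoxymethoxy)-2,2-dimethyl-6-(3-methylbut-2-en-1-yl)-4H-1,3-benzodioxin-4-one | CC1(C)OC(=O)c2c(O1)cc(OCOC)c(CC=C(C)C)c2C(=O)c1c(OC)cc(C)c(Br)c1OCOC | intermediate
19 | diisobutylaluminium alkoxide of the C4 lactol of 18 (racemic) | CC(C)C[Al](CC(C)C)OC1OC(C)(C)Oc2cc(OCOC)c(CC=C(C)C)c(C(=O)c3c(OC)cc(C)c(Br)c3OCOC)c12 | intermediate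
20 | 2-[3-bromo-6-methoxy-2-(methoxymethoxy)-4-methylbenzoyl]-6-hydroxy-4-(methoxymethoxy)-3-(3-methylbut-2-en-1-yl)benzaldehyde | O=Cc1c(O)cc(OCOC)c(CC=C(C)C)c1C(=O)c1c(OC)cc(C)c(Br)c1OCOC | intermediate
21 | pestalone B | COc1cc(C)c(Br)c(O)c1C(=O)c1c(C=O)c(O)cc(O)c1CC=C(C)C | target

**Step count**

Total: 10 steps. Longest linear sequence: 8 steps (steps 1, 2, 3, 6, 7, 8, 9, 10); the dioxinone branch (steps 4, 5) joins at step 6.

**Steps most likely to fail**

Step 7. The enolised 1,2-diketone may not offer a free B1 carbonyl, the substrate may drain into a cyclic hemiketal by closure through oxygen, or the vicinal dicarbonyl may fragment under base before the weakly nucleophilic dioxinone carbon closes the ring. The fallback sets out from 15 and opens the dioxinone before the ring closure, so that B2 becomes an ordinary β-keto ester methylene. Heating 15 in toluene with methanol at 110 °C (retro-[4+2] to the acylketene and trapping) should give methyl 8-[3-bromo-6-methoxy-2-(methoxymethoxy)-4-methylphenyl]-6-(3-methylbut-2-en-1-yl)-3,5,7,8-tetraoxooctanoate F1. Cs2CO3 in MeOH followed by AcOH (the known ketene-trapping variant of the aldol aromatisation) should give the methyl 6-aroyl-2,4-dihydroxy-5-prenylbenzoate F2. One equivalent of MOMCl with i-Pr2NEt should protect the non-chelated B5 hydroxyl to give the mono-MOM ester F3. Excess i-Bu2AlH in CH2Cl2 (-78 to 0 °C) should reduce the ester to the salicyl alcohol F4, and MnO2 in CH2Cl2 should oxidise the benzylic alcohol, coming back to the route at 20. This fallback shares the α-diketone acceptor and the hydride exposure of the benzophenone carbonyl with the main route.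

Step 6. The dianion may add to the ketone carbonyl of 6 in place of the amide carbonyl, or proton transfer may outrun the slow meeting of a secondary carbanion and a hindered amide. The fallback sets out from 3 and 13 and makes the B6–B1 bond by an aldol reaction followed by oxidation. Aryllithium 5 (from 3 as in step 3) is trapped with N-methoxy-N-methylacetamide to give 1-[3-bromo-6-methoxy-2-(methoxymethoxy)-4-methylphenyl]ethanone F5. SeO2 in wet dioxane at 90 °C (Riley oxidation) should give the arylglyoxal F6, which is dried by azeotropic distillation. Dianion 14 should add to the aldehyde carbonyl of F6 in THF at -78 °C to give the β-hydroxy ketone F7 as a mixture of diastereomers, and Dess–Martin periodinane (CH2Cl2, NaHCO3) should oxidise the carbinol, coming back to the route at 15.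

Step 9. The aluminium hemiacetal may collapse at low temperature and be reduced past the aldehyde stage, or hydride may attack the benzophenone carbonyl. A diaryl carbinol formed next to the aldehyde would close to a lactol and could not simply be reoxidised to the ketone, so excess hydride must be avoided in the main step. The fallback sets out from 18 and separates reduction from the aldehyde oxidation state: LiBH4 in THF at 0 °C should reduce the benzodioxinone fully, with loss of acetone, to the salicyl alcohol F8 (the same compound as F4) while sparing the hindered ketone, and MnO2 in CH2Cl2 should then oxidise the benzylic alcohol, coming back to the route at 20.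

**Further compounds**

F1 | step 7 | methyl 8-[3-bromo-6-methoxy-2-(methoxymethoxy)-4-methylphenyl]-6-(3-methylbut-2-en-1-yl)-3,5,7,8-tetraoxooctanoate (racemic) | COC(=O)CC(=O)CC(=O)C(CC=C(C)C)C(=O)C(=O)c1c(OC)cc(C)c(Br)c1OCOC
F2 | step 7 | methyl 6-[3-bromo-6-methoxy-2-(methoxymethoxy)-4-methylbenzoyl]-2,4-dihydroxy-5-(3-methylbut-2-en-1-yl)benzoate | COC(=O)c1c(O)cc(O)c(CC=C(C)C)c1C(=O)c1c(OC)cc(C)c(Br)c1OCOC
F3 | step 7 | methyl 6-[3-bromo-6-methoxy-2-(methoxymethoxy)-4-methylbenzoyl]-2-hydroxy-4-(methoxymethoxy)-5-(3-methylbut-2-en-1-yl)benzoate | COC(=O)c1c(O)cc(OCOC)c(CC=C(C)C)c1C(=O)c1c(OC)cc(C)c(Br)c1OCOC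
F4 | step 7 | [3-bromo-6-methoxy-2-(methoxymethoxy)-4-methylphenyl][3-hydroxy-2-(hydroxymethyl)-5-(methoxymethoxy)-6-(3-methylbut-2-en-1-yl)phenyl]methanone | OCc1c(O)cc(OCOC)c(CC=C(C)C)c1C(=O)c1c(OC)cc(C)c(Br)c1OCOC
F5 | step 6 | 1-[3-bromo-6-methoxy-2-(methoxymethoxy)-4-methylphenyl]ethanone | CC(=O)c1c(OC)cc(C)c(Br)c1OCOC
F6 | step 6 | 2-[3-bromo-6-methoxy-2-(methoxymethoxy)-4-methylphenyl]-2-oxoacetaldehyde | O=CC(=O)c1c(OC)cc(C)c(Br)c1OCOC
F7 | step 6 | 6-{3-[2-(3-bromo-6-methoxy-2-(methoxymethoxy)-4-methylphenyl)-1-hydroxy-2-oxoethyl]-6-methyl-2-oxohept-5-en-1-yl}-2,2-dimethyl-4H-1,3-dioxin-4-one (mixture of diastereomers) | CC1(C)OC(=O)C=C(CC(=O)C(CC=C(C)C)C(O)C(=O)c2c(OC)cc(C)c(Br)c2OCOC)O1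
F8 | step 9 | [3-bromo-6-methoxy-2-(methoxymethoxy)-4-methylphenyl][3-hydroxy-2-(hydroxymethyl)-5-(methoxymethoxy)-6-(3-methylbut-2-en-1-yl)phenyl]methanone | OCc1c(O)cc(OCOC)c(CC=C(C)C)c1C(=O)c1c(OC)cc(C)c(Br)c1OCOC
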